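The side-chain oxygen on C2' and quinone carbon C4 are separated only by C1' and ring carbon C3, so O2' can be bonded to C4 as the ring oxygen of a 2-alkyl-2,3-dihydrobenzofuran (atoms C4, C3, C1', C2', O), a latent quinone carbonyl plus side-chain alcohol. One enantioselective palladium-catalysed carboalkoxylation of a 2-allylphenol with (E)-1-bromodec-1-ene forms O–C2' and C3'–C4', closes this ring and sets C2' as R. The phenol carries three different ethers: OMe for the future C5 methoxy, OBn para to the phenol oxygen to direct the later oxidative ring opening, and OMOM for the future C2 hydroxyl.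

Key step: step 8

Remark: quinone carbons are numbered C1–C6 as in the target (C2 OH, C3 side chain, C5 OMe), the side chain C1'–C13'; the configuration required at C2' is R. Which antipode of the chiral ligand in step 8 gives 2R cannot be predicted and is assumed to be settled by a screen.

**Route**

Step 1
Reactants: 1 2,4,5-trimethoxybenzaldehyde
Product: 2 2,4-dihydroxy-5-methoxybenzaldehyde
Conditions: AlCl3 (excess), CH2Cl2, 0 °C to rt; aqueous work-up
Reagents that add atoms: none
Why: Regioselective Lewis-acid O-demethylation, in which AlCl3 bound to the aldehyde should cleave only the ortho and para methyl ethers conjugated to the complexed carbonyl and leave the meta 5-OMe.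

Step 2
Reactants: 2 2,4-dihydroxy-5-methoxybenzaldehyde; 3 allyl bromide
Product: 4 2-hydroxy-5-methoxy-4-(prop-2-en-1-yloxy)benzaldehyde
Conditions: KHCO3, KI (cat.), MeCN, 60 °C
Reagents that add atoms: none
Why: Williamson etherification in which the weak base ionises only the more acidic 4-OH, the 2-OH being held in a hydrogen bond to the aldehyde.

Step 3
Reactants: 4 2-hydroxy-5-methoxy-4-(prop-2-en-1-yloxy)benzaldehyde
Product: 5 5-methoxy-2-(methoxymethoxy)-4-(prop-2-en-1-yloxy)benzaldehyde
Conditions: MOMCl, iPr2NEt, CH2Cl2, 0 °C to rt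
Reagents that add atoms: chloromethyl methyl ether, COCCl
Why: Acetal-type O-alkylation (MOM protection) of the remaining phenol, giving a group that tolerates base, heat and hydrogenation and later leaves a quinone oxygen under mild acid.

Step 4
Reactants: 5 5-methoxy-2-(methoxymethoxy)-4-(prop-2-en-1-yloxy)benzaldehyde
Product: 7 5-methoxy-2-(methoxymethoxy)-4-(prop-2-en-1-yloxy)phenol, via aryl formate 6 (not isolated)
Conditions: mCPBA, CH2Cl2, 0 °C to rt; NaHCO3 wash; then Et3N (cat.), MeOH, rt
Reagents that add atoms: 3-chloroperbenzoic acid, OOC(=O)c1cccc(Cl)c1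
Why: Dakin-type Baeyer–Villiger oxidation in which the electron-rich aryl group migrates to give the formate, which methanol cleaves, while the monosubstituted allyl ether alkene is epoxidised far more slowly.

Step 5
Reactants: 7 5-methoxy-2-(methoxymethoxy)-4-(prop-2-en-1-yloxy)phenol
Product: 8 1-(allyloxy)-4-(benzyloxy)-2-methoxy-5-(methoxymethoxy)benzene
Conditions: BnBr, K2CO3, DMF, rt
Reagents that add atoms: benzyl bromide, BrCc1ccccc1
Why: Williamson benzylation of the new phenol, marking the oxygen para to the future ring oxygen for release by hydrogenolysis.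

Step 6
Reactants: 8 1-(allyloxy)-4-(benzyloxy)-2-methoxy-5-(methoxymethoxy)benzene
Product: 9 2-allyl-4-(benzyloxy)-6-methoxy-3-(methoxymethoxy)phenol
Conditions: N,N-diethylaniline, 190 °C, argon
Reagents that add atoms: none
Why: Aromatic Claisen rearrangement ([3,3]-sigmatropic shift, then tautomerisation) to the only free ortho carbon, which lies between the phenol oxygen and the MOM ether.

Step 7
Reactants: 10 1-decyne
Product: 12 (E)-1-bromodec-1-ene, via alkenylzirconocene chloride 11 (not isolated)
Conditions: Cp2Zr(H)Cl, THF, rt; then NBS, 0 °C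
Reagents that add atoms: N-bromosuccinimide, O=C1CCC(=O)N1Br
Why: Hydrozirconation adds Zr–H syn with zirconium on the terminal carbon, and bromodezirconation with retention then gives the E alkenyl bromide.

Step 8
Reactants: 9 2-allyl-4-(benzyloxy)-6-methoxy-3-(methoxymethoxy)phenol; 12 (E)-1-bromodec-1-ene
Product: 13 (2R)-5-(benzyloxy)-7-methoxy-4-(methoxymethoxy)-2-[(2E)-undec-2-en-1-yl]-2,3-dihydro-1-benzofuran
Conditions: Pd2(dba)3 (2.5 mol%), TADDOL-derived chiral monophosphite (7.5 mol%), NaOtBu, toluene, 90 °C
Reagents that add atoms: none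
Why: Proposed new method: zerovalent palladium bearing the chiral monodentate ligand adds oxidatively to the C–Br bond of 12 with retention of the E geometry, the sodium phenoxide of 9 displaces bromide on the divalent palladium, the allyl C=C inserts syn into the Pd–O bond to form O–C2' and leave palladium on the primary carbon C3', and C(sp3)–C(sp2) reductive elimination forms C3'–C4' and returns zerovalent palladium. The closest known reaction types are the non-asymmetric palladium-catalysed carboalkoxylation of 2-allylphenols to 2-substituted dihydrobenzofurans and the enantioselective carboalkoxylation of γ-hydroxyalkenes with aryl or alkenyl bromides to tetrahydrofurans; joining the two on a phenol is the untested extension. The single ring closes in the 5-exo-trig mode. The C2 stereocentre arises in the insertion, where the chiral ligand alone distinguishes the two faces of the terminal alkene because 9 is achiral, and the ligand antipode leading to 2R is fixed in a preliminary screen. Insertion must outrun base-induced isomerisation of the allyl group to the propenylphenol, and reductive elimination must outrun β-hydride loss; the electron-rich phenoxide flanked by OMe, the OMOM group beside the benzylic carbon that limits the allyl rotamers, and the bulky electron-rich ligand should secure this.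

Step 9
Reactants: 13 (2R)-5-(benzyloxy)-7-methoxy-4-(methoxymethoxy)-2-[(2E)-undec-2-en-1-yl]-2,3-dihydro-1-benzofuran
Product: 14 (2R)-7-methoxy-4-(methoxymethoxy)-2-undecyl-2,3-dihydro-1-benzofuran-5-ol
Conditions: H2 (1 atm), 10% Pd/C, EtOAc, rt
Reagents that add atoms: none
Why: Heterogeneous catalytic hydrogenation should saturate the alkene and hydrogenolyse the benzyl ether in one operation, and the C2–O bond is neither benzylic nor allylic, so the stereocentre is untouched.

Step 10
Reactants: 14 (2R)-7-methoxy-4-(methoxymethoxy)-2-undecyl-2,3-dihydro-1-benzofuran-5-ol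
Product: 15 3-[(2R)-2-hydroxytridecyl]-5-methoxy-2-(methoxymethoxy)-1,4-benzoquinone
Conditions: PhI(OAc)2, MeCN/H2O (4:1), 0 °C; crude 14 used at once
Reagents that add atoms: water, O
Why: Hypervalent-iodine oxidation of a para-alkoxyphenol to the para-quinone (the tocopherol-to-tocopherylquinone type of ring opening), in which water adds at C7a para to the phenol and the hemiketal collapses by breaking the aryl–O bond, so the C2'–O bond and its R configuration are retained.

Step 11
Reactants: 15 3-[(2R)-2-hydroxytridecyl]-5-methoxy-2-(methoxymethoxy)-1,4-benzoquinone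
Product: 16 (2R)-1-[5-methoxy-2-(methoxymethoxy)-3,6-dioxocyclohexa-1,4-dien-1-yl]tridecan-2-yl acetate
Conditions: Ac2O, pyridine, DMAP (cat.), CH2Cl2, 0 °C
Reagents that add atoms: acetic anhydride, CC(=O)OC(C)=O
Why: Base-mediated O-acetylation of the only free hydroxyl, which also blocks any later closure of this oxygen onto the quinone and does not involve the stereocentre.

Step 12
Reactants: 16 (2R)-1-[5-methoxy-2-(methoxymethoxy)-3,6-dioxocyclohexa-1,4-dien-1-yl]tridecan-2-yl acetate
Product: 17 (2R)-1-(2-hydroxy-5-methoxy-3,6-dioxocyclohexa-1,4-dien-1-yl)tridecan-2-yl acetate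
Conditions: TFA/CH2Cl2 (1:10), 0 °C; aqueous work-up
Reagents that add atoms: none
Why: Acid-catalysed acetal cleavage of the methoxymethyl group, which on a quinone oxygen behaves like a MOM ester and should be far more labile than the secondary acetate or the vinylogous methyl ester at C5.

**Compound list**

1 | 2,4,5-trimethoxybenzaldehyde | COc1cc(OC)c(C=O)cc1OC | starting material
2 | 2,4-dihydroxy-5-methoxybenzaldehyde | COc1cc(C=O)c(O)cc1O | intermediate
3 | allyl bromide | C=CCBr | starting material
4 | 2-hydroxy-5-methoxy-4-(prop-2-en-1-yloxy)benzaldehyde | C=CCOc1cc(O)c(C=O)cc1OC | intermediate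
5 | 5-methoxy-2-(methoxymethoxy)-4-(prop-2-en-1-yloxy)benzaldehyde | C=CCOc1cc(OCOC)c(C=O)cc1OC | intermediate
6 | 5-methoxy-2-(methoxymethoxy)-4-(prop-2-en-1-yloxy)phenyl formate | C=CCOc1cc(OCOC)c(OC=O)cc1OC | intermediate
7 | 5-methoxy-2-(methoxymethoxy)-4-(prop-2-en-1-yloxy)phenol | C=CCOc1cc(OCOC)c(O)cc1OC | intermediate
8 | 1-(allyloxy)-4-(benzyloxy)-2-methoxy-5-(methoxymethoxy)benzene | C=CCOc1cc(OCOC)c(OCc2ccccc2)cc1OC | intermediate
9 | 2-allyl-4-(benzyloxy)-6-methoxy-3-(methoxymethoxy)phenol | C=CCc1c(O)c(OC)cc(OCc2ccccc2)c1OCOC | intermediate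
10 | 1-decyne | C#CCCCCCCCC | starting material
11 | chloro[(E)-dec-1-en-1-yl]bis(cyclopentadienyl)zirconium | CCCCCCCC/C=C/[Zr](Cl)(C1C=CC=C1)C1C=CC=C1 | intermediate
12 | (E)-1-bromodec-1-ene | CCCCCCCC/C=C/Br | intermediate
13 | (2R)-5-(benzyloxy)-7-methoxy-4-(methoxymethoxy)-2-[(2E)-undec-2-en-1-yl]-2,3-dihydro-1-benzofuran | CCCCCCCC/C=C/C[C@@H]1Cc2c(OCOC)c(OCc3ccccc3)cc(OC)c2O1 | intermediate
14 | (2R)-7-methoxy-4-(methoxymethoxy)-2-undecyl-2,3-dihydro-1-benzofuran-5-ol | CCCCCCCCCCC[C@@H]1Cc2c(OCOC)c(O)cc(OC)c2O1 | intermediate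
15 | 3-[(2R)-2-hydroxytridecyl]-5-methoxy-2-(methoxymethoxy)-1,4-benzoquinone | CCCCCCCCCCC[C@H](CC1=C(OCOC)C(=O)C=C(OC)C1=O)O | intermediate
16 | (2R)-1-[5-methoxy-2-(methoxymethoxy)-3,6-dioxocyclohexa-1,4-dien-1-yl]tridecan-2-yl acetate | CCCCCCCCCCC[C@H](CC1=C(OCOC)C(=O)C=C(OC)C1=O)OC(C)=O | intermediate
17 | (2R)-1-(2-hydroxy-5-methoxy-3,6-dioxocyclohexa-1,4-dien-1-yl)tridecan-2-yl acetate | CCCCCCCCCCC[C@H](CC1=C(O)C(=O)C=C(OC)C1=O)OC(C)=O | target

Total step count: 12. Longest linear sequence: 11 steps (steps 1–6, then 8–12); step 7 is a one-step branch.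

**Steps most likely to fail**

Step 8. The insertion may show poor facial selectivity, the phenoxide may isomerise the allyl group to the conjugated propenyl group before ring closure, or the alkylpalladium may lose a β-hydride before coupling. The fallback uses known chemistry, sets out from 9 and comes back at 16, and gives up the dihydrobenzofuran. The phenol is benzylated (BnBr, K2CO3, DMF) to 1,4-bis(benzyloxy)-2-methoxy-5-(methoxymethoxy)-6-(prop-2-en-1-yl)benzene F1. Buffered mCPBA epoxidation of the terminal alkene should give the racemic arylmethyloxirane F2. Hydrolytic kinetic resolution with the chiral cobalt salen acetate complex [N,N'-bis(3,5-di-tert-butylsalicylidene)cyclohexane-1,2-diamine]Co(OAc) and 0.55 equivalents of water, using the catalyst antipode that consumes the R epoxide, should leave the (S)-arylmethyloxirane F3 and remove the other enantiomer as the (R)-arylpropane-1,2-diol F4. Opening at the terminal carbon with decylmagnesium bromide and catalytic CuI does not touch the stereocentre and should give the (R)-aryltridecan-2-ol F5. Acetylation (Ac2O, pyridine) gives the bis-benzyl acetate F6, hydrogenolysis (H2, Pd/C) gives the hydroquinone acetate F7, and oxidation with PhI(OAc)2 in MeCN gives 16.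

Step 10. Water may be delivered ortho to the phenol and not para, or the acetic acid formed may strip the MOM group so that the freed side-chain alcohol closes back onto the quinone. The fallback separates oxidation from ring opening, sets out from 14 and comes back at 15. PhI(OAc)2 in dry methanol with NaHCO3 at −10 °C should add methanol at C7a and give the ring-closed para-quinone monoketal F8 (both C7a epimers), which is isolated. Wet silica gel or dilute oxalic acid in THF/H2O at 0 °C then hydrolyses the ketal, and the hemiketal opens to 15 under nearly neutral conditions.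

Step 12. The acid may partly cleave the acetate, or the formaldehyde-derived cation may be captured by the nucleophilic C6 of the hydroxyquinone. The fallback reverses the order of deprotection and acylation, sets out from 15 and comes back at 17. Dilute aqueous HCl in THF at 0 °C, where the formaldehyde released is hydrated, should give 2-hydroxy-3-[(2R)-2-hydroxytridecyl]-5-methoxy-1,4-benzoquinone F9. Ac2O and pyridine give the diacetate F10. Aqueous NaHCO3 in THF at 0 °C then hydrolyses only the quinonyl acetate, a vinylogous anhydride, and leaves the secondary acetate of 17.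

**Further compounds**

F1 | step 8 | 1,4-bis(benzyloxy)-2-methoxy-5-(methoxymethoxy)-6-(prop-2-en-1-yl)benzene | C=CCc1c(OCc2ccccc2)c(OC)cc(OCc2ccccc2)c1OCOC
F2 | step 8 | rac-2-{[2,5-bis(benzyloxy)-3-methoxy-6-(methoxymethoxy)phenyl]methyl}oxirane | C(c1c(OCc2ccccc2)c(OC)cc(OCc2ccccc2)c1OCOC)C1CO1
F3 | step 8 | (2S)-2-{[2,5-bis(benzyloxy)-3-methoxy-6-(methoxymethoxy)phenyl]methyl}oxirane | C(c1c(OCc2ccccc2)c(OC)cc(OCc2ccccc2)c1OCOC)[C@H]1CO1
F4 | step 8 | (2R)-3-[2,5-bis(benzyloxy)-3-methoxy-6-(methoxymethoxy)phenyl]propane-1,2-diol | C(c1c(OCc2ccccc2)c(OC)cc(OCc2ccccc2)c1OCOC)[C@@H](O)CO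
F5 | step 8 | (2R)-1-[2,5-bis(benzyloxy)-3-methoxy-6-(methoxymethoxy)phenyl]tridecan-2-ol | CCCCCCCCCCC[C@H](Cc1c(OCc2ccccc2)c(OC)cc(OCc2ccccc2)c1OCOC)O
F6 | step 8 | (2R)-1-[2,5-bis(benzyloxy)-3-methoxy-6-(methoxymethoxy)phenyl]tridecan-2-yl acetate | CCCCCCCCCCC[C@H](Cc1c(OCc2ccccc2)c(OC)cc(OCc2ccccc2)c1OCOC)OC(C)=O
F7 | step 8 | (2R)-1-[2,5-dihydroxy-3-methoxy-6-(methoxymethoxy)phenyl]tridecan-2-yl acetate | CCCCCCCCCCC[C@H](Cc1c(O)c(OC)cc(O)c1OCOC)OC(C)=O
F8 | step 10 | (2R)-7,7a-dimethoxy-4-(methoxymethoxy)-2-undecyl-3,7a-dihydro-1-benzofuran-5(2H)-one | CCCCCCCCCCC[C@@H]1CC2=C(OCOC)C(=O)C=C(OC)C2(OC)O1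
F9 | step 12 | 2-hydroxy-3-[(2R)-2-hydroxytridecyl]-5-methoxy-1,4-benzoquinone | CCCCCCCCCCC[C@H](CC1=C(O)C(=O)C=C(OC)C1=O)O
F10 | step 12 | (2R)-1-[2-(acetyloxy)-5-methoxy-3,6-dioxocyclohexa-1,4-dien-1-yl]tridecan-2-yl acetate | CCCCCCCCCCC[C@H](CC1=C(OC(C)=O)C(=O)C=C(OC)C1=O)OC(C)=O
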